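Everything rests on disconnecting the bond between the secondary benzylic carbinol carbon on C3 of ring A and the neighbouring CH2. Tracing the tertiary C(CH3)2OH back to an isopropenyl group (Markovnikov hydration in the forward sense) turns the side chain into a homoallylic alcohol. One catalytic enantioselective methallylboration of the ring A C3 aldehyde therefore forms that C–C bond, installs the only stereocentre as (R) and brings in the last four carbons. Its precursor is the fully assembled diaryl ether aldehyde: ring A with C1 benzyl ester, C2 methoxy and C3 formyl groups, joined through the C6 oxygen to ring B, whose phenol is benzylated and whose hydroxymethyl group is silylated.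

Key step: step 8

Remark: ring A is numbered C1 (carboxyl-bearing), C2 (OMe), C3 (side chain), C6 (aryloxy). The (R)-phosphoric acid in step 8 is assumed to select the same aldehyde face as it does with benzaldehyde, which corresponds to the (R)-carbinol here (priorities OH > aryl > CH2 > H). The assignment would be confirmed on 15 by MTPA ester analysis, and the (S)-acid used instead if the sense proves opposite.

Step 1
Reactants: 1 4-fluoro-2-methoxybenzaldehyde
Product: 2 1-(dimethoxymethyl)-4-fluoro-2-methoxybenzene
Conditions: HC(OMe)3, MeOH, p-TsOH·H2O (cat.), rt; Et3N quench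
Reagents that add atoms: trimethyl orthoformate, COC(OC)OC
Why: Acid-catalysed acetalisation, driven by the orthoformate as water scavenger, should mask the aldehyde against butyllithium in the next step.

Step 2
Reactants: 2 1-(dimethoxymethyl)-4-fluoro-2-methoxybenzene
Product: 5 benzyl 6-fluoro-3-formyl-2-methoxybenzoate, via aryllithium 3 (not isolated), via acetal ester 4 (not isolated)
Conditions: n-BuLi (1.1 equiv), THF, −78 °C; cannulated into ClCO2Bn (1.5 equiv), THF, −78 °C; then 1 M HCl, THF, rt
Reagents that add atoms: benzyl chloroformate, O=C(Cl)OCc1ccccc1; water, O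
Why: Directed ortho-metalation should remove the most acidic ring proton, the one flanked by fluorine and methoxy, after which the 2,6-disubstituted aryllithium is acylated once by the chloroformate (the hindered ester resists a second addition) and aqueous acid hydrolyses the acetal.

Step 3
Reactants: 6 2-hydroxy-3-methoxy-5-methylbenzaldehyde
Product: 8 2,3-dihydroxy-5-methylbenzaldehyde, via cyclic bromoborate 7 (not isolated)
Conditions: BBr3 (2.2 equiv), CH2Cl2, −78 °C to rt; then H2O
Reagents that add atoms: none
Why: Lewis acid-mediated cleavage of the aryl methyl ether (BBr3 demethylation) should proceed through a catechol borate that is hydrolysed on work-up, the aldehyde being tolerated as in the demethylation of ortho-vanillin-type substrates.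

Step 4
Reactants: 8 2,3-dihydroxy-5-methylbenzaldehyde
Product: 9 3-(benzyloxy)-2-hydroxy-5-methylbenzaldehyde
Conditions: NaH (2.2 equiv), DMSO, rt; BnBr (1.0 equiv), rt; then 1 M HCl
Reagents that add atoms: benzyl bromide, BrCc1ccccc1
Why: Williamson etherification of the doubly deprotonated catechol should occur at O3, because the O2 oxide is delocalised into and chelated by the ortho formyl group and is the poorer nucleophile, the established way to mono-alkylate 2,3-dihydroxybenzaldehydes.

Step 5
Reactants: 9 3-(benzyloxy)-2-hydroxy-5-methylbenzaldehyde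
Product: 10 2-(benzyloxy)-6-(hydroxymethyl)-4-methylphenol
Conditions: NaBH4, MeOH, 0 °C
Reagents that add atoms: none
Why: Borohydride reduction of the aryl aldehyde should give the salicyl alcohol without touching the benzyl ether.

Step 6
Reactants: 10 2-(benzyloxy)-6-(hydroxymethyl)-4-methylphenol
Product: 11 2-(benzyloxy)-6-{[(tert-butyldimethylsilyl)oxy]methyl}-4-methylphenol
Conditions: TBSCl (1.05 equiv), imidazole, CH2Cl2, 0 °C
Reagents that add atoms: tert-butyldimethylsilyl chloride, CC(C)(C)[Si](C)(C)Cl
Why: Silyl ether formation should be selective for the primary benzylic alcohol over the doubly ortho-substituted, hydrogen-bonded phenol, as in the mono-silylation of salicyl alcohol.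

Step 7
Reactants: 5 benzyl 6-fluoro-3-formyl-2-methoxybenzoate; 11 2-(benzyloxy)-6-{[(tert-butyldimethylsilyl)oxy]methyl}-4-methylphenol
Product: 12 benzyl 6-[2-(benzyloxy)-6-{[(tert-butyldimethylsilyl)oxy]methyl}-4-methylphenoxy]-3-formyl-2-methoxybenzoate
Conditions: K2CO3 (1.5 equiv), DMF, 60 °C
Reagents that add atoms: none
Why: Nucleophilic aromatic substitution (SNAr, addition–elimination) should work because the fluorine of 5 is para to the formyl and ortho to the ester group, so the electron-rich phenoxide of 11 displaces it through a stabilised Meisenheimer adduct, while the poorly soluble KF formed should leave the silyl ether intact.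

Step 8
Reactants: 12 benzyl 6-[2-(benzyloxy)-6-{[(tert-butyldimethylsilyl)oxy]methyl}-4-methylphenoxy]-3-formyl-2-methoxybenzoate; 13 methallyl pinacol boronate
Product: 15 benzyl 6-[2-(benzyloxy)-6-{[(tert-butyldimethylsilyl)oxy]methyl}-4-methylphenoxy]-3-[(1R)-1-hydroxy-3-methylbut-3-en-1-yl]-2-methoxybenzoate, via pinacol borate ester 14 (not isolated)
Conditions: (R)-3,3'-bis(2,4,6-triisopropylphenyl)-1,1'-binaphthyl-2,2'-diyl hydrogen phosphate (5 mol%), 13 (1.5 equiv), toluene, −30 °C; then aq. NaHCO3
Reagents that add atoms: methallyl pinacol boronate 13, CC(=C)CB1OC(C)(C)C(C)(C)O1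
Why: The phosphoric acid proton binds a boronate oxygen while its phosphoryl oxygen holds the formyl hydrogen, the aldehyde oxygen coordinates boron, and the methallyl γ-carbon is delivered to the carbonyl carbon through a closed six-membered chair transition state with the aryl group equatorial, giving borate 14, which is hydrolysed on work-up. The closest known reaction type is the chiral phosphoric acid-catalysed allylboration of aromatic aldehydes with allyl pinacol boronates. No ring is closed. The new carbinol stereocentre is set by the catalyst alone, the (R)-acid being expected to direct attack to the aldehyde face that gives the (R)-alcohol, since the substrate has no other stereocentre. The step needs enantioface selectivity and a suppressed uncatalysed background; the substrate secures this because the conjugated aryl aldehyde is its only boron-binding electrophile and because every protic group (acid, phenol, primary alcohol) is capped, so no internal Brønsted acid opens a racemic pathway.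

Step 9
Reactants: 15 benzyl 6-[2-(benzyloxy)-6-{[(tert-butyldimethylsilyl)oxy]methyl}-4-methylphenoxy]-3-[(1R)-1-hydroxy-3-methylbut-3-en-1-yl]-2-methoxybenzoate
Product: 16 benzyl 6-[2-(benzyloxy)-6-{[(tert-butyldimethylsilyl)oxy]methyl}-4-methylphenoxy]-3-[(1R)-1,3-dihydroxy-3-methylbutyl]-2-methoxybenzoate
Conditions: Co(acac)2 (20 mol%), PhSiH3 (2.5 equiv), O2 (1 atm), THF, rt
Reagents that add atoms: dioxygen, O=O
Why: In the Mukaiyama hydration a cobalt hydride formed from the silane should transfer a hydrogen atom to the terminal CH2 of the 1,1-disubstituted alkene, the tertiary radical is trapped by O2 and the peroxide is reduced by the silane, giving the Markovnikov tertiary alcohol without affecting the carbinol stereocentre, the benzyl groups or the silyl ether.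

Step 10
Reactants: 16 benzyl 6-[2-(benzyloxy)-6-{[(tert-butyldimethylsilyl)oxy]methyl}-4-methylphenoxy]-3-[(1R)-1,3-dihydroxy-3-methylbutyl]-2-methoxybenzoate
Product: 17 benzyl 6-[2-(benzyloxy)-6-(hydroxymethyl)-4-methylphenoxy]-3-[(1R)-1,3-dihydroxy-3-methylbutyl]-2-methoxybenzoate
Conditions: Bu4NF (1.2 equiv), AcOH (1.2 equiv), THF, 0 °C to rt
Reagents that add atoms: none
Why: Fluoride-mediated desilylation should cleave the primary silyl ether through formation of the strong Si–F bond, the acetic acid buffer keeping the hindered benzyl ester and the diaryl ether untouched.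

Step 11
Reactants: 17 benzyl 6-[2-(benzyloxy)-6-(hydroxymethyl)-4-methylphenoxy]-3-[(1R)-1,3-dihydroxy-3-methylbutyl]-2-methoxybenzoate
Product: 18 3-[(1R)-1,3-dihydroxy-3-methylbutyl]-6-[2-hydroxy-6-(hydroxymethyl)-4-methylphenoxy]-2-methoxybenzoic acid
Conditions: H2 (1 atm), 10% Pd/C, EtOAc, rt
Reagents that add atoms: none
Why: Catalytic hydrogenolysis should cleave the O–CH2Ph bonds of the aryl benzyl ether and the benzyl ester much faster than the benzylic C–OH bonds, which need acid activation to be reduced, so that under neutral conditions, with the reaction stopped at complete debenzylation, the acid, the phenol and both benzylic alcohols should be released with the stereocentre unchanged.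

Compound list
1 | 4-fluoro-2-methoxybenzaldehyde | COc1cc(F)ccc1C=O | starting material
2 | 1-(dimethoxymethyl)-4-fluoro-2-methoxybenzene | COc1cc(F)ccc1C(OC)OC | intermediate
3 | [3-(dimethoxymethyl)-6-fluoro-2-methoxyphenyl]lithium | COc1c([Li])c(F)ccc1C(OC)OC | intermediate
4 | benzyl 3-(dimethoxymethyl)-6-fluoro-2-methoxybenzoate | COc1c(C(OC)OC)ccc(F)c1C(=O)OCc1ccccc1 | intermediate
5 | benzyl 6-fluoro-3-formyl-2-methoxybenzoate | COc1c(C=O)ccc(F)c1C(=O)OCc1ccccc1 | intermediate
6 | 2-hydroxy-3-methoxy-5-methylbenzaldehyde | COc1cc(C)cc(C=O)c1O | starting material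
7 | 2-bromo-6-methyl-1,3,2-benzodioxaborole-4-carbaldehyde | Cc1cc(C=O)c2OB(Br)Oc2c1 | intermediate
8 | 2,3-dihydroxy-5-methylbenzaldehyde | Cc1cc(O)c(O)c(C=O)c1 | intermediate
9 | 3-(benzyloxy)-2-hydroxy-5-methylbenzaldehyde | Cc1cc(OCc2ccccc2)c(O)c(C=O)c1 | intermediate
10 | 2-(benzyloxy)-6-(hydroxymethyl)-4-methylphenol | Cc1cc(CO)c(O)c(OCc2ccccc2)c1 | intermediate
11 | 2-(benzyloxy)-6-{[(tert-butyldimethylsilyl)oxy]methyl}-4-methylphenol | Cc1cc(CO[Si](C)(C)C(C)(C)C)c(O)c(OCc2ccccc2)c1 | intermediate
12 | benzyl 6-[2-(benzyloxy)-6-{[(tert-butyldimethylsilyl)oxy]methyl}-4-methylphenoxy]-3-formyl-2-methoxybenzoate | COc1c(C=O)ccc(Oc2c(OCc3ccccc3)cc(C)cc2CO[Si](C)(C)C(C)(C)C)c1C(=O)OCc1ccccc1 | intermediate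
13 | methallyl pinacol boronate (4,4,5,5-tetramethyl-2-(2-methylprop-2-en-1-yl)-1,3,2-dioxaborolane) | CC(=C)CB1OC(C)(C)C(C)(C)O1 | starting material
14 | benzyl 6-[2-(benzyloxy)-6-{[(tert-butyldimethylsilyl)oxy]methyl}-4-methylphenoxy]-2-methoxy-3-{(1R)-3-methyl-1-[(4,4,5,5-tetramethyl-1,3,2-dioxaborolan-2-yl)oxy]but-3-en-1-yl}benzoate | COc1c([C@H](OB2OC(C)(C)C(C)(C)O2)CC(C)=C)ccc(Oc2c(OCc3ccccc3)cc(C)cc2CO[Si](C)(C)C(C)(C)C)c1C(=O)OCc1ccccc1 | intermediate
15 | benzyl 6-[2-(benzyloxy)-6-{[(tert-butyldimethylsilyl)oxy]methyl}-4-methylphenoxy]-3-[(1R)-1-hydroxy-3-methylbut-3-en-1-yl]-2-methoxybenzoate | COc1c([C@H](O)CC(C)=C)ccc(Oc2c(OCc3ccccc3)cc(C)cc2CO[Si](C)(C)C(C)(C)C)c1C(=O)OCc1ccccc1 | intermediate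
16 | benzyl 6-[2-(benzyloxy)-6-{[(tert-butyldimethylsilyl)oxy]methyl}-4-methylphenoxy]-3-[(1R)-1,3-dihydroxy-3-methylbutyl]-2-methoxybenzoate | COc1c([C@H](O)CC(C)(C)O)ccc(Oc2c(OCc3ccccc3)cc(C)cc2CO[Si](C)(C)C(C)(C)C)c1C(=O)OCc1ccccc1 | intermediate
17 | benzyl 6-[2-(benzyloxy)-6-(hydroxymethyl)-4-methylphenoxy]-3-[(1R)-1,3-dihydroxy-3-methylbutyl]-2-methoxybenzoate | COc1c([C@H](O)CC(C)(C)O)ccc(Oc2c(OCc3ccccc3)cc(C)cc2CO)c1C(=O)OCc1ccccc1 | intermediate
18 | 3-[(1R)-1,3-dihydroxy-3-methylbutyl]-6-[2-hydroxy-6-(hydroxymethyl)-4-methylphenoxy]-2-methoxybenzoic acid (CNP0452050.1) | COc1c([C@H](O)CC(C)(C)O)ccc(Oc2c(O)cc(C)cc2CO)c1C(=O)O | target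

Total step count: 11.
Longest linear sequence: 9 steps (6 to 18 through steps 3 to 11). The ring A branch (steps 1 and 2) joins at step 7.

Steps most likely to fail

Step 8. The ortho methoxy group and the bulky aryloxy ester framework may disturb the two-point binding of the aldehyde to the acid, giving poor enantioface discrimination or letting an uncatalysed addition compete. The fallback sets out from 12 and comes back at 15, and sets the stereocentre by ketone reduction instead of carbonyl allylation. Indium-mediated Barbier addition of methallyl bromide to 12 (indium powder, THF/H2O, rt) is aldehyde-selective and should give racemic benzyl 6-[2-(benzyloxy)-6-{[(tert-butyldimethylsilyl)oxy]methyl}-4-methylphenoxy]-3-(1-hydroxy-3-methylbut-3-en-1-yl)-2-methoxybenzoate F1. Buffered Dess–Martin oxidation (NaHCO3, CH2Cl2, 0 °C) should give the β,γ-unsaturated aryl ketone benzyl 6-[2-(benzyloxy)-6-{[(tert-butyldimethylsilyl)oxy]methyl}-4-methylphenoxy]-2-methoxy-3-(3-methylbut-3-enoyl)benzoate F2 without moving the double bond into conjugation. Corey–Bakshi–Shibata reduction with (S)-1-methyl-3,3-diphenyltetrahydro-1H,3H-pyrrolo[1,2-c][1,3,2]oxazaborole and catecholborane (toluene, −78 °C, where the alkene is not hydroborated) should then give the (R)-alcohol 15, the aryl group acting as the large substituent.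

Step 2. The aryllithium may add twice to the chloroformate, giving a diaryl ketone, or may lose LiF to an aryne during the transfer. The fallback sets out from 2 and comes back at 5. Compound 2 is lithiated as before and aryllithium 3 is quenched in the same flask at −78 °C with dry CO2, a carboxylation that cannot over-add, giving lithium 3-(dimethoxymethyl)-6-fluoro-2-methoxybenzoate F3, which is not isolated. Acidification with 1 M HCl hydrolyses the acetal and should give 6-fluoro-3-formyl-2-methoxybenzoic acid F4. O-Alkylation of its carboxylate with BnBr and KHCO3 in DMF at rt (SN2 at the benzylic carbon, indifferent to the hindrance around the carboxyl group) should return 5.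

Step 7. Fluoride released during the substitution, together with the heating that the doubly ortho-substituted phenoxide may need, may remove the silyl group, after which the benzylic alkoxide would compete as nucleophile. The fallback sets out from 10 and 5 and comes back at 12, reversing the order of silylation and ether formation. Phenol 10, with its benzylic alcohol free, is coupled with 5 (K2CO3, DMF, 50 °C); carbonate deprotonates only the phenol, so the phenoxide should arylate and give benzyl 6-[2-(benzyloxy)-6-(hydroxymethyl)-4-methylphenoxy]-3-formyl-2-methoxybenzoate F5. Silylation of the primary alcohol (TBSCl, imidazole, CH2Cl2, 0 °C), now with no fluoride source present, should give 12.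

Further compounds
F1 | step 8 | racemic benzyl 6-[2-(benzyloxy)-6-{[(tert-butyldimethylsilyl)oxy]methyl}-4-methylphenoxy]-3-(1-hydroxy-3-methylbut-3-en-1-yl)-2-methoxybenzoate | COc1c(C(O)CC(C)=C)ccc(Oc2c(OCc3ccccc3)cc(C)cc2CO[Si](C)(C)C(C)(C)C)c1C(=O)OCc1ccccc1
F2 | step 8 | benzyl 6-[2-(benzyloxy)-6-{[(tert-butyldimethylsilyl)oxy]methyl}-4-methylphenoxy]-2-methoxy-3-(3-methylbut-3-enoyl)benzoate | COc1c(C(=O)CC(C)=C)ccc(Oc2c(OCc3ccccc3)cc(C)cc2CO[Si](C)(C)C(C)(C)C)c1C(=O)OCc1ccccc1
F3 | step 2 | lithium 3-(dimethoxymethyl)-6-fluoro-2-methoxybenzoate | [Li+].COc1c(C(OC)OC)ccc(F)c1C([O-])=O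
F4 | step 2 | 6-fluoro-3-formyl-2-methoxybenzoic acid | COc1c(C=O)ccc(F)c1C(=O)O
F5 | step 7 | benzyl 6-[2-(benzyloxy)-6-(hydroxymethyl)-4-methylphenoxy]-3-formyl-2-methoxybenzoate | COc1c(C=O)ccc(Oc2c(OCc3ccccc3)cc(C)cc2CO)c1C(=O)OCc1ccccc1
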